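**Retrosynthetic overview**
1. Target ⇒ O-debenzylation, catalyst-controlled transfer hydrogenation at C-7' and acetonide removal lead back to a trans 7'-oxo lactone.
2. Butyrolactone ⇒ γ-keto ester + formaldehyde: aldol at C-4, lactonization onto the ester, C-4 equilibrated trans to C-3.
3. Key C-4–C-7' bond ⇒ enantioselective intermolecular Stetter reaction. The complete β-O-4 aryl aldehyde becomes an acyl anion (Breslow enaminol of a chiral triazolylidene) and adds to a methyl 2-(arylmethyl)acrylate. C-3 is set in the enolate protonation.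
4. Aldehyde ⇒ Evans syn glycolate aldol (aryloxyacetyl imide + O-benzylvanillin) for the threo (7''S,8''S) unit, then LiBH4, acetonide, Br→CHO. Acrylate ⇒ arylboronic acid + methyl 2-(bromomethyl)acrylate.
5. Ring order: temporary 1,3-dioxane (step 5), butyrolactone after the key step (step 9), dioxane opened again (step 10). All arenes are bought.

Locants: lactone C-2 to C-5; C-7' is the carbinol carbon on C-4; C-7''/C-8''/C-9'' is the glycerol chain.
The enantiomer of the triazolium catalyst of step 8 is chosen by trial so as to protonate the enolate on the face that gives (2R)-18; either antipode can be made from the corresponding phenylalaninol.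
Catalyst of step 8 (three operations from the phenylalaninol-derived 5-benzylmorpholin-3-one): COc1cccc(OC)c1-[n+]1cn2c(n1)COCC2Cc1ccccc1.F[B-](F)(F)F

**Step 1**
Reactants: 1 4-bromo-2-methoxyphenol; 2 bromoacetic acid
Product: 3 2-(4-bromo-2-methoxyphenoxy)acetic acid
Conditions: NaOH (2.2 equiv), H2O, reflux; then HCl to pH 1
Reagents that add atoms: none
Why: Williamson ether synthesis, in which the phenoxide displaces bromide from bromoacetate by SN2; no stereocentre is involved.

**Step 2**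
Reactants: 3 2-(4-bromo-2-methoxyphenoxy)acetic acid; 4 (R)-4-benzyloxazolidin-2-one
Product: 6 (R)-4-benzyl-3-[2-(4-bromo-2-methoxyphenoxy)acetyl]oxazolidin-2-one, via mixed anhydride 5 (not isolated)
Conditions: pivaloyl chloride, Et3N, THF, −20 °C; then LiCl, 4, −20 °C to rt
Reagents that add atoms: none
Why: Mixed-anhydride N-acylation, in which the LiCl/Et3N-activated oxazolidinone attacks the less hindered aryloxyacetyl carbonyl and the auxiliary stereocentre is untouched.

**Step 3**
Reactants: 6 (R)-4-benzyl-3-[2-(4-bromo-2-methoxyphenoxy)acetyl]oxazolidin-2-one; 7 4-benzyloxy-3-methoxybenzaldehyde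
Product: 9 (R)-4-benzyl-3-[(2R,3S)-3-(4-benzyloxy-3-methoxyphenyl)-2-(4-bromo-2-methoxyphenoxy)-3-hydroxypropanoyl]oxazolidin-2-one, via boron enolate 8 (not isolated)
Conditions: Bu2BOTf, i-Pr2NEt, CH2Cl2, −78 to 0 °C; 7, −78 to 0 °C; then pH 7 buffer, MeOH, 30% H2O2, 0 °C
Reagents that add atoms: none
Why: Evans syn aldol, in which the (Z)-boron enolate reacts through a Zimmerman–Traxler chair on the face away from the auxiliary benzyl group and sets C-8'' and C-7'' together as the syn (threo) pair.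

**Step 4**
Reactants: 9 Evans syn aldol adduct
Product: 10 (1S,2S)-1-(4-benzyloxy-3-methoxyphenyl)-2-(4-bromo-2-methoxyphenoxy)propane-1,3-diol
Conditions: LiBH4, THF, MeOH (2 equiv), 0 °C
Reagents that add atoms: none
Why: Reductive cleavage of the imide at its exocyclic carbonyl; aryl bromide and benzyl ether are inert, no stereocentre is touched, and the C-8'' descriptor changes from R to S only through CIP priorities.

**Step 5**
Reactants: 10 threo 1,3-diol
Product: 11 (4S,5S)-4-(4-benzyloxy-3-methoxyphenyl)-5-(4-bromo-2-methoxyphenoxy)-2,2-dimethyl-1,3-dioxane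
Conditions: 2,2-dimethoxypropane, pyridinium p-toluenesulfonate (5 mol %), CH2Cl2, rt
Reagents that add atoms: 2,2-dimethoxypropane COC(C)(C)OC
Why: Acid-catalysed transacetalization closes the six-membered acetonide over the only two hydroxyl groups without breaking a C–O bond at a stereocentre.

**Step 6**
Reactants: 11 bromo acetonide
Product: 13 4-{[(4S,5S)-4-(4-benzyloxy-3-methoxyphenyl)-2,2-dimethyl-1,3-dioxan-5-yl]oxy}-3-methoxybenzaldehyde, via aryllithium 12 (not isolated)
Conditions: n-BuLi (1.1 equiv), THF, −78 °C; DMF, −78 to 0 °C; then H2O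
Reagents that add atoms: N,N-dimethylformamide CN(C)C=O
Why: Bromine–lithium exchange followed by formylation with DMF; the exchange at −78 °C is faster than any deprotonation of the benzyl ether or acetal.

**Step 7**
Reactants: 14 (4-benzyloxy-3-methoxyphenyl)boronic acid; 15 methyl 2-(bromomethyl)acrylate
Product: 16 methyl 2-(4-benzyloxy-3-methoxybenzyl)acrylate
Conditions: Pd(PPh3)4 (3 mol %), K2CO3, THF/H2O (10:1), 60 °C
Reagents that add atoms: none
Why: Suzuki–Miyaura allylic arylation through a 2-(methoxycarbonyl)allylpalladium complex whose two termini are equivalent, so only one regioisomer can form.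

**Step 8 (key step)**
Reactants: 13 β-O-4 aryl aldehyde; 16 methyl 2-(4-benzyloxy-3-methoxybenzyl)acrylate
Product: 18 methyl (2R)-2-(4-benzyloxy-3-methoxybenzyl)-4-{4-[((4S,5S)-4-(4-benzyloxy-3-methoxyphenyl)-2,2-dimethyl-1,3-dioxan-5-yl)oxy]-3-methoxyphenyl}-4-oxobutanoate, via Breslow enaminol 17 (not isolated)
Conditions: the appropriate enantiomer of 5-benzyl-2-(2,6-dimethoxyphenyl)-5,6-dihydro-8H-[1,2,4]triazolo[3,4-c][1,4]oxazin-2-ium tetrafluoroborate (15 mol %), KOt-Bu (12 mol %), 16 (1.5 equiv), toluene, 4 Å sieves, 0 °C to rt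
Reagents that add atoms: none
Why: Enantioselective intermolecular Stetter reaction, in which the carbene turns the aldehyde carbon into a nucleophilic enaminol that adds to the unsubstituted β-carbon of the acrylate, and the ester enolate is then protonated inside the chiral catalyst pocket, setting C-3 as R; benzoin formation is reversible and base is kept below the catalyst loading so that 18 does not racemize.

**Step 9**
Reactants: 18 γ-keto ester
Product: 21 (3R,4R)-3-(4-benzyloxy-3-methoxybenzyl)-4-{4-[((4S,5S)-4-(4-benzyloxy-3-methoxyphenyl)-2,2-dimethyl-1,3-dioxan-5-yl)oxy]-3-methoxybenzoyl}dihydrofuran-2(3H)-one, via lithium enolate 19 (not isolated), via hydroxymethyl ketone 20 (not isolated)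
Conditions: LiN(SiMe3)2 (1.05 equiv), THF, −78 °C; HCHO gas (cracked paraformaldehyde), −78 to −40 °C; AcOH; then 1,8-diazabicyclo[5.4.0]undec-7-ene (10 mol %), CH2Cl2, rt
Reagents that add atoms: formaldehyde C=O
Why: Crossed aldol and lactonization, in which the ketone CH2 (more acidic and less hindered than the ester α-CH) is deprotonated selectively, the enolate takes up monomeric formaldehyde, the new primary alcohol closes the lactone by 5-exo-trig attack on the ester, and the amidine base equilibrates only the ketone α-centre, so C-4 settles as R, trans to the C-3 benzyl group.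

**Step 10**
Reactants: 21 keto lactone acetonide
Product: 22 (3R,4R)-3-(4-benzyloxy-3-methoxybenzyl)-4-{4-[((1S,2S)-1-(4-benzyloxy-3-methoxyphenyl)-1,3-dihydroxypropan-2-yl)oxy]-3-methoxybenzoyl}dihydrofuran-2(3H)-one
Conditions: 1 M aq HCl/THF (1:4), rt
Reagents that add atoms: none
Why: Acid-catalysed acetal hydrolysis, done at the ketone stage because no ionizable C-7' carbinol is yet present that could cyclize onto the neighbouring benzyl ring; the trans lactone is already the thermodynamic isomer.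

**Step 11**
Reactants: 22 keto lactone diol
Product: 23 (3R,4R)-3-(4-benzyloxy-3-methoxybenzyl)-4-[(R)-{4-[((1S,2S)-1-(4-benzyloxy-3-methoxyphenyl)-1,3-dihydroxypropan-2-yl)oxy]-3-methoxyphenyl}(hydroxy)methyl]dihydrofuran-2(3H)-one
Conditions: RuCl[(1R,2R)-TsNCHPhCHPhNH2](p-cymene) (3 mol %), HCO2H/Et3N (5:2), EtOAc, 30 °C
Reagents that add atoms: none
Why: Noyori–Ikariya asymmetric transfer hydrogenation, in which the outer-sphere hydride and proton transfer holds the aryl ring under the η6-arene and delivers hydride to the Si face, so the (R,R) catalyst gives the (7'R) carbinol (the same sense as acetophenone to (R)-1-phenylethanol) against the modest Felkin preference for 7'S; lactone, free diol and benzyl ethers are inert.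

**Step 12**
Reactants: 23 dibenzyl ether of the target
Product: 24 (3R,4R)-4-[(R)-{4-[((1S,2S)-1,3-dihydroxy-1-(4-hydroxy-3-methoxyphenyl)propan-2-yl)oxy]-3-methoxyphenyl}(hydroxy)methyl]-3-(4-hydroxy-3-methoxybenzyl)dihydrofuran-2(3H)-one
Conditions: H2 (1 atm), 10% Pd/C, EtOAc/EtOH, rt, stopped after 2 equiv H2
Reagents that add atoms: none
Why: Hydrogenolysis of the two aryl benzyl ethers, which under neutral conditions at 1 atm is much faster than C–O cleavage of the secondary benzylic alcohols; no stereocentre is touched.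

**Compound list**
1 | 4-bromo-2-methoxyphenol | COc1cc(Br)ccc1O | starting material
2 | bromoacetic acid | OC(=O)CBr | starting material
3 | 2-(4-bromo-2-methoxyphenoxy)acetic acid | COc1cc(Br)ccc1OCC(=O)O | intermediate
4 | (R)-4-benzyloxazolidin-2-one | O=C1N[C@H](Cc2ccccc2)CO1 | starting material
5 | 2-(4-bromo-2-methoxyphenoxy)acetic pivalic anhydride (not isolated) | COc1cc(Br)ccc1OCC(=O)OC(=O)C(C)(C)C | intermediate
6 | (R)-4-benzyl-3-[2-(4-bromo-2-methoxyphenoxy)acetyl]oxazolidin-2-one | COc1cc(Br)ccc1OCC(=O)N1C(=O)OC[C@H]1Cc1ccccc1 | intermediate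
7 | 4-benzyloxy-3-methoxybenzaldehyde | COc1cc(C=O)ccc1OCc1ccccc1 | starting material
8 | (Z)-dibutylboron enolate of 6 (not isolated) | CCCCB(CCCC)O/C(=C\Oc1ccc(Br)cc1OC)N1C(=O)OC[C@H]1Cc1ccccc1 | intermediate
9 | (2R,3S) Evans syn aldol adduct on the (R)-auxiliary | COc1cc(Br)ccc1O[C@@H](C(=O)N1C(=O)OC[C@H]1Cc1ccccc1)[C@@H](O)c1ccc(OCc2ccccc2)c(OC)c1 | intermediate
10 | (1S,2S)-1-(4-benzyloxy-3-methoxyphenyl)-2-(4-bromo-2-methoxyphenoxy)propane-1,3-diol | COc1cc(Br)ccc1O[C@@H](CO)[C@@H](O)c1ccc(OCc2ccccc2)c(OC)c1 | intermediate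
11 | (4S,5S)-4-(4-benzyloxy-3-methoxyphenyl)-5-(4-bromo-2-methoxyphenoxy)-2,2-dimethyl-1,3-dioxane | COc1cc(Br)ccc1O[C@H]1COC(C)(C)O[C@H]1c1ccc(OCc2ccccc2)c(OC)c1 | intermediate
12 | aryllithium from 11 (not isolated) | COc1cc([Li])ccc1O[C@H]1COC(C)(C)O[C@H]1c1ccc(OCc2ccccc2)c(OC)c1 | intermediate
13 | 4-{[(4S,5S)-4-(4-benzyloxy-3-methoxyphenyl)-2,2-dimethyl-1,3-dioxan-5-yl]oxy}-3-methoxybenzaldehyde | COc1cc(C=O)ccc1O[C@H]1COC(C)(C)O[C@H]1c1ccc(OCc2ccccc2)c(OC)c1 | intermediate
14 | (4-benzyloxy-3-methoxyphenyl)boronic acid | COc1cc(B(O)O)ccc1OCc1ccccc1 | starting material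
15 | methyl 2-(bromomethyl)acrylate | COC(=O)C(=C)CBr | starting material
16 | methyl 2-(4-benzyloxy-3-methoxybenzyl)acrylate | COC(=O)C(=C)Cc1ccc(OCc2ccccc2)c(OC)c1 | intermediate
17 | Breslow enaminol of 13 and the triazolylidene (not isolated, C=C geometry open; hand of the catalyst not drawn here or in its salt above) | OC(c1ccc(O[C@H]2COC(C)(C)O[C@H]2c2ccc(OCc3ccccc3)c(OC)c2)c(OC)c1)=C1N(c2c(OC)cccc2OC)N=C2COCC(Cc3ccccc3)N12 | intermediate
18 | methyl (2R)-2-(4-benzyloxy-3-methoxybenzyl)-4-oxo-4-aryl-butanoate (aryl as in 13) | COc1cc(C[C@H](CC(=O)c2ccc(O[C@H]3COC(C)(C)O[C@H]3c3ccc(OCc4ccccc4)c(OC)c3)c(OC)c2)C(=O)OC)ccc1OCc1ccccc1 | intermediate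
19 | lithium (Z)-enolate of the ketone in 18 (not isolated) | [Li]O/C(c1ccc(O[C@H]2COC(C)(C)O[C@H]2c2ccc(OCc3ccccc3)c(OC)c2)c(OC)c1)=C\[C@@H](Cc1ccc(OCc2ccccc2)c(OC)c1)C(=O)OC | intermediate
20 | methyl (2R)-2-(4-benzyloxy-3-methoxybenzyl)-3-(hydroxymethyl)-4-oxo-4-aryl-butanoate, both C-3 epimers (not isolated) | COc1cc(C[C@H](C(CO)C(=O)c2ccc(O[C@H]3COC(C)(C)O[C@H]3c3ccc(OCc4ccccc4)c(OC)c3)c(OC)c2)C(=O)OC)ccc1OCc1ccccc1 | intermediate
21 | (3R,4R) trans 7'-oxo lactone, acetonide | COc1cc(C[C@H]2C(=O)OC[C@@H]2C(=O)c2ccc(O[C@H]3COC(C)(C)O[C@H]3c3ccc(OCc4ccccc4)c(OC)c3)c(OC)c2)ccc1OCc1ccccc1 | intermediate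
22 | (3R,4R) trans 7'-oxo lactone, free (7''S,8''S) diol | COc1cc(C[C@H]2C(=O)OC[C@@H]2C(=O)c2ccc(O[C@@H](CO)[C@@H](O)c3ccc(OCc4ccccc4)c(OC)c3)c(OC)c2)ccc1OCc1ccccc1 | intermediate
23 | (3R,4R,7'R,7''S,8''S) dibenzyl ether of the target | COc1cc(C[C@H]2C(=O)OC[C@@H]2[C@@H](O)c2ccc(O[C@@H](CO)[C@@H](O)c3ccc(OCc4ccccc4)c(OC)c3)c(OC)c2)ccc1OCc1ccccc1 | intermediate
24 | CNP0233652.1 | COc1cc(C[C@H]2C(=O)OC[C@@H]2[C@@H](O)c2ccc(O[C@@H](CO)[C@@H](O)c3ccc(O)c(OC)c3)c(OC)c2)ccc1O | target

**Totals:** 12 steps. The longest linear sequence is 11 steps (steps 1–6 and 8–12); step 7 is a one-step side branch.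

**Steps most likely to fail**

Step 8. The electron-rich, bulky aldehyde may rest at the benzoin stage, add slowly to the α-substituted acrylate, or give a lower ee than simpler aldehydes. The fallback sets out from 11 and comes back at 18. It shifts the polarity reversal to C-4, using an α-halo ketone as an α-carbonyl cation equivalent, and forms the C-3–C-4 bond instead.
- Aryllithium 12, made from 11 as in step 6, is acylated with 2-chloro-N-methoxy-N-methylacetamide to give the chloromethyl ketone F1.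
- 3-(4-Benzyloxy-3-methoxyphenyl)propanoic acid is loaded onto (S)-4-benzyloxazolidin-2-one by the method of step 2 to give the propanoyl imide F2.
- The sodium enolate of F2 (NaN(SiMe3)2, THF, −78 °C) is alkylated by F1 (NaI) on the face away from the auxiliary benzyl group to give the (2R) keto imide F3.
- MeOMgBr in MeOH/CH2Cl2 at 0 °C exchanges the auxiliary for methoxide and gives 18.

Step 9. Possible failures are double hydroxymethylation, E1cB opening of the β-acyloxy ketone, and poor capture of gaseous formaldehyde. The fallback sets out from 18 and comes back at 21. It replaces the basic enolate by a Lewis-acid aldol in water.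
- Me3SiOTf/Et3N in CH2Cl2 at 0 °C gives the trimethylsilyl enol ether F4.
- F4 undergoes a Mukaiyama aldol with aqueous formaldehyde under Yb(OTf)3 (10 mol %) in THF/H2O to give 20, now isolated.
- Warming 20 with pyridinium p-toluenesulfonate in toluene closes the lactone, and brief treatment with Et3N equilibrates C-4 to the trans isomer 21.

Step 11. The catalyst works against the substrate's Felkin preference at an α-branched ketone, so the reaction may be slow, give a poor 7'R:7'S ratio, or leak through the C-4 epimer. The fallback sets out from 21 and comes back at 23. It accepts the substrate bias and inverts afterwards.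
- LiBH(s-Bu)3 in THF at −78 °C reduces 21 under Felkin control to the (7'S) alcohol acetonide F5.
- Mitsunobu reaction of F5 (4-nitrobenzoic acid, PPh3, diisopropyl azodicarboxylate, toluene, −20 °C) gives with inversion the (7'R) 4-nitrobenzoate F6.
- K2CO3 in MeOH at 0 °C frees the (7'R) alcohol acetonide F7.
- AcOH/H2O/THF at 35 °C removes the acetonide to give 23.

**Further compounds**
F1 | step 8 | 2-chloro-1-(4-{[(4S,5S)-4-(4-benzyloxy-3-methoxyphenyl)-2,2-dimethyl-1,3-dioxan-5-yl]oxy}-3-methoxyphenyl)ethan-1-one | COc1cc(C(=O)CCl)ccc1O[C@H]1COC(C)(C)O[C@H]1c1ccc(OCc2ccccc2)c(OC)c1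
F2 | step 8 | (S)-4-benzyl-3-[3-(4-benzyloxy-3-methoxyphenyl)propanoyl]oxazolidin-2-one | COc1cc(CCC(=O)N2C(=O)OC[C@@H]2Cc2ccccc2)ccc1OCc1ccccc1
F3 | step 8 | (S)-4-benzyl-3-[(2R)-2-(4-benzyloxy-3-methoxybenzyl)-4-oxo-4-aryl-butanoyl]oxazolidin-2-one (aryl as in 13) | COc1cc(C[C@H](CC(=O)c2ccc(O[C@H]3COC(C)(C)O[C@H]3c3ccc(OCc4ccccc4)c(OC)c3)c(OC)c2)C(=O)N2C(=O)OC[C@@H]2Cc2ccccc2)ccc1OCc1ccccc1
F4 | step 9 | (Z)-trimethylsilyl enol ether of 18 | C[Si](C)(C)O/C(c1ccc(O[C@H]2COC(C)(C)O[C@H]2c2ccc(OCc3ccccc3)c(OC)c2)c(OC)c1)=C\[C@@H](Cc1ccc(OCc2ccccc2)c(OC)c1)C(=O)OC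
F5 | step 11 | (3R,4R,7'S) hydroxy lactone acetonide | COc1cc(C[C@H]2C(=O)OC[C@@H]2[C@H](O)c2ccc(O[C@H]3COC(C)(C)O[C@H]3c3ccc(OCc4ccccc4)c(OC)c3)c(OC)c2)ccc1OCc1ccccc1
F6 | step 11 | (3R,4R,7'R) 4-nitrobenzoate acetonide | COc1cc(C[C@H]2C(=O)OC[C@@H]2[C@@H](OC(=O)c2ccc(cc2)[N+](=O)[O-])c2ccc(O[C@H]3COC(C)(C)O[C@H]3c3ccc(OCc4ccccc4)c(OC)c3)c(OC)c2)ccc1OCc1ccccc1
F7 | step 11 | (3R,4R,7'R) hydroxy lactone acetonide | COc1cc(C[C@H]2C(=O)OC[C@@H]2[C@@H](O)c2ccc(O[C@H]3COC(C)(C)O[C@H]3c3ccc(OCc4ccccc4)c(OC)c3)c(OC)c2)ccc1OCc1ccccc1
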